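The target is what I want from this flask, and I want it by hand, from where the flask must end and how soon it gets there.

    starting material ⇌ target (K1 = 39, k1 = 0.043 s⁻¹)
    solid substrate ⇌ starting material, rate k2*(cs2 - [starting material]) while solid is left; crystals form when [starting material] > cs2 (cs2 = 33 mM, k2 = 0.057 s⁻¹)

solid substrate 0.050 M; time 1.0 h

1. at 1.0 h, what has stopped the reaction, if anything has (for what has run out or reacted, a solid counts together with what of it has only dissolved) (forward and back rates have come level / all of the solid substrate has reacted / it is still moving)
2. part of the solid substrate that has turned into other species by 1.0 h (what has only dissolved does not count)
3. amount of target at 1.0 h, in percent of the solid substrate charged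
4. amount of starting material at 1.0 h, in percent of the solid substrate charged

- as a solid, counted per litre of solution: solid substrate
- at the start none of the solid substrate is in solution
- what has only dissolved of solid substrate counts as not reacted
- starting material means what is dissolved; the solid is not counted in it
- the reaction counts as stopped when no species that holds the solid substrate changes by six tenths of a point or more over the second half of the time
- run time (flask): 1.0 h

I begin with the main step by itself, starting material ⇌ target (K1 = 39, k1 = 0.043 s⁻¹), in a solution that already holds the whole charge. At balance [target]/[starting material] equals 39, so 2.50% of what is dissolved stays starting material; I call this part the balance share and carry it. It gives 2.50% starting material and 97.5% target, with 97.5% converted, and the step relaxes with a half-life of 0.262 min.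

Next I add the dissolving, solid substrate ⇌ starting material, rate k2*(cs2 - [starting material]) while solid is left; crystals form when [starting material] > cs2 (cs2 = 33 mM, k2 = 0.057 s⁻¹), which changes the road and leaves that share as it is. While solid lasts and the way back is still small, feed and drain level at [starting material] near 18.8 mM, lower than the solubility of 33 mM, so I expect no crystals. The feed at that level is 0.809 mM s⁻¹, which takes in the charge in about 1.03 min. At balance [starting material] is 1.25 mM, far below the solubility, so I expect the whole charge to be in solution by then.

Last comes the clock. The dissolving and 5 relaxation half-lives together take 2.34 min, far shorter than 1.0 h, so I expect forward and back rates to have come level.

The forecast says forward and back rates have come level, with 97.5% converted, 97.5% target and 2.5% starting material, holding that “all the solid is gone within a few minutes at most”.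

The flask gives forward and back rates have come level, with 97.5% converted, 97.5% target and 2.50% starting material, and the solid substrate already stood at 0% after 0.0500 h. In the neighbour flask with 0.020 M of solid substrate, the balance share puts [starting material] at 0.500 mM, again lower than the solubility, and that flask ends with 2.50% starting material and 97.5% target.

The constants used here were set for the occasion; no experiment stands behind them.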